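The rate constants stand for no real mixture; the run is a simulation.

The coupling constants of left-handed over right-handed substrate stand at a ratio of 1.64, the selectivity factor. Our decision for the next run is how to heat it and what to charge, so that the flask gets the most from that ratio.

    partner + free catalyst + left-handed substrate → free catalyst + left-handed product (k1 = 0.614 M⁻² s⁻¹, Ea1 = 59.0 kJ mol⁻¹)
    partner + free catalyst + right-handed substrate → free catalyst + right-handed product (k2 = 0.375 M⁻² s⁻¹, Ea2 = 58.0 kJ mol⁻¹)
    left-handed substrate + racemization catalyst ⇌ right-handed substrate + racemization catalyst, rate k3*[racemization catalyst]*[left-handed substrate] forward; the back reaction follows from the equilibrium constant (k3 = 0.141 M⁻¹ s⁻¹, Ea3 = 57.0 kJ mol⁻¹)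
    racemization catalyst + impurity → spent catalyst (k4 = 183 M⁻¹ s⁻¹, Ea4 = 38.0 kJ mol⁻¹)
    free catalyst + added ligand ⇌ idle complex, settled at all times (K5 = 84 M⁻¹, ΔH5 = −20.0 kJ mol⁻¹)
    partner → decomposition product (k6 = 7.53 × 10⁻⁶ s⁻¹, Ea6 = 113 kJ mol⁻¹)
    (constants at 90 °C)

the same everywhere: left-handed substrate 0.50 M; partner 2.00 equiv; free catalyst 2.6 mol%; racemization catalyst 10 mol%; impurity 13 mM; added ligand 8.0 mM; right-handed substrate 0.50 M; time 30 min
- maple: at 105 °C until 10 min, from then on at 90 °C
- ash: temperature 90 °C
- alder: temperature 105 °C

- free catalyst is single-handed; left-handed substrate and right-handed substrate are mirror images of each other, charged as a racemate, each of them at the stated concentration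
- all constants are for 90 °C and move with temperature by the activation energies and enthalpies

1. the flask that comes out highest in share of left-handed product in all that became left-handed product or right-handed product, or "all alike" when all lie within 1.5 percentage points (maple / ash / alder / all alike)
2. share of left-handed product in all that became left-handed product or right-handed product, maple
3. share of left-handed product in all that became left-handed product or right-handed product, ash
4. share of left-handed product in all that became left-handed product or right-handed product, alder

If racemization held the two substrates equal, the share would be 62.1%. That is our ceiling. To see how far below it we land, we freeze what hardly moves.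

The impurity, the smaller charge, has a half-life near 0.0758 s against the racemization catalyst, much shorter than the run. So we reckon with c(racemization catalyst) at 37.0 mM. The balance with the added ligand gives c(free catalyst) of 9.46 mM. Heating from 90 °C to 105 °C speeds the left-handed coupling 2.2-fold and racemization 2.1-fold, nearly alike. So we freeze the ratios across temperature as well.

Now we define the draw ratio: the pseudo-first-order constant with which coupling takes left-handed substrate, over the constant with which racemization turns it. At the start it is 1.11. The substrate cancels, so it falls in step with c(partner). Partner and substrates are charged equal, so its mean over conversion is 0.557, half the start.

Coupling takes left-handed substrate faster, and racemization closes a relative gap at twice its constant. The balanced gap is therefore the draw ratio times (1 − 1/selectivity factor), divided by two. With the mean draw ratio that is 10.8%, which gives a share of 59.3%. The gap opens from zero, which lifts the share a little, so we commit to a value between 59.3% and 62.1% in each flask. Our decision follows: choose the temperature for conversion and spend nothing on a schedule, and keep the racemization catalyst charged above the impurity.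

The forecast says all alike, with 60.4% for maple, 60.2% for ash and 60.5% for alder. Its ground: “Racemization relaxes in about 50–100 s, comparable to early coupling, so it only partly keeps up.” Our lower figure stands below its value for ash.

The simulation gives 60.4% for maple, 60.2% for ash and 60.4% for alder, so the answer is all alike, as forecast. In maple the draw ratio reads 0.64 at 1.36 min and 0.082 at 30.0 min, forward racemization alone, and the first reading already lies below our starting 1.11. A neighbour of maple charged with 0.500 equiv of partner starts at a draw ratio of 0.278, and the same halving gives a share of 61.4%. The computed flask gives 61.9%, with 37.5% of the two substrates together charged standing as right-handed substrate at the end.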